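**Retrosynthetic overview**
- The C–Cl bond comes last, by invertive chlorination of a bromohydrin that arises from CBS reduction of a bromomethyl ketone; the bromomethyl ketone comes from a methyl ketone.
- The methyl ketone is a 1-acetyl-2-bromocyclohexene. It is disconnected by a one-carbon ring expansion: the cyclopentane ring C2–C3–C4–C5–C6 of a diazo aldol adduct grows to the cyclohexene when C1 (the diazo carbon) is inserted between C2 and C6.
- Enabling feature: the vinylic bromide carbon C2, its sp2 neighbour C1 and the side-chain carbon on C1 form a masked 2-bromo-1-acylcycloalkene. C2 maps onto a ketone carbon, C1 onto a diazo carbon and the side chain onto the acyl group of diazoacetone. The quaternary C3 beside C2 carries no hydrogen.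
- The C4–Br stereocentre is set before the ring expansion: CBS desymmetrisation of 2,2-dimethylcyclopentane-1,3-dione, then triflate/bromide inversion.
- Ring order: the only ring is bought as a cyclopentane and expanded to the cyclohexene in step 5.

Key step: step 5

Remarks on the chemistry: ring locants follow the target name (C1 bears the side chain, C2 the vinylic Br, C3 the two methyls, C4 the secondary Br). 2,2-Dimethylcyclopentane-1,3-dione and 1,1,1-trifluoropentane-2,4-dione are taken as commercial. The CBS catalyst enantiomers are chosen by the usual large/small model and should be confirmed on the first batch (rotation of the known ketol 2, Mosher ester of 11).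

Step 1
Reactants: 1 2,2-dimethylcyclopentane-1,3-dione
Product: 2 (3S)-3-hydroxy-2,2-dimethylcyclopentan-1-one
Conditions: (R)-Me-CBS (10 mol %), catecholborane (1.0 equiv), toluene, −60 °C; aq. NaOH work-up
Reagents that add atoms: none
Why: Corey–Bakshi–Shibata desymmetrising mono-reduction of a prochiral 2,2-disubstituted 1,3-dione, in which the quaternary carbon is the large flank, so the (R)-catalyst should give the (S)-carbinol.

Step 2
Reactants: 2 (3S)-3-hydroxy-2,2-dimethylcyclopentan-1-one
Product: 4 (3R)-3-bromo-2,2-dimethylcyclopentan-1-one, via triflate 3 (not isolated)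
Conditions: Tf2O, pyridine, CH2Cl2, −40 °C; crude 3, then LiBr, acetone, 0 °C to rt
Reagents that add atoms: triflic anhydride, O=S(=O)(OS(=O)(=O)C(F)(F)F)C(F)(F)F (atoms kept only in 3); lithium bromide, [Li+].[Br-]
Why: SN2 displacement of a secondary triflate by bromide with inversion should set the (R)-C–Br centre; the carbon is neopentylic but sits in a cyclopentane, and the acyl-bearing quaternary neighbour disfavours Wagner–Meerwein shift and offers no hydrogen for elimination toward the ketone.

Step 3
Reactants: 5 1,1,1-trifluoropentane-2,4-dione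
Product: 6 1-diazopropan-2-one (diazoacetone)
Conditions: MsN3, Et3N, H2O (1 equiv), MeCN, rt; used as a solution
Reagents that add atoms: methanesulfonyl azide, CS(=O)(=O)N=[N+]=[N-]
Why: Detrifluoroacetylative diazo transfer (Regitz-type) to the activated methylene, with loss of the trifluoroacetyl group as its N-sulfonyl amide, should give the terminal diazo ketone.

Step 4
Reactants: 4 (3R)-3-bromo-2,2-dimethylcyclopentan-1-one; 6 1-diazopropan-2-one
Product: 7 1-[(3R)-3-bromo-1-hydroxy-2,2-dimethylcyclopentyl]-1-diazopropan-2-one (both C1 epimers)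
Conditions: LDA, THF, −78 °C (6, 1.3 equiv); then 4; AcOH quench at −78 °C
Reagents that add atoms: none
Why: Aldol-type addition of the lithiated diazo ketone (deprotonated at the diazo carbon) to the ketone, quenched cold to prevent retro-aldol; the new carbinol centre is destroyed in step 5, so its configuration is irrelevant.

Step 5
Reactants: 7 1-[(3R)-3-bromo-1-hydroxy-2,2-dimethylcyclopentyl]-1-diazopropan-2-one
Product: 8 1-[(4R)-2,4-dibromo-3,3-dimethylcyclohex-1-en-1-yl]ethan-1-one
Conditions: SnBr4 (1.5 equiv), CH2Cl2, −40 to 0 °C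
Reagents that add atoms: tin(IV) bromide, Br[Sn](Br)(Br)Br
Why: Proposed new method: SnBr4 should ionise the tertiary C–OH bond of 7 to an alkenyldiazonium ion; loss of N2 gives a destabilised α-acyl vinyl cation at C1, the ring bond C6–C2 shifts to C1 so that the five-membered ring C2–C3–C4–C5–C6 becomes the six-membered ring with a cyclic vinyl cation at C2, and bromide from the bromostannate counter-ion adds to C2. The closest known reaction type is the Lewis-acid-promoted vinyl-cation ring expansion of β-hydroxy-α-diazo ketones derived from cycloalkanones, where the ring-expanded cation is intercepted by C–H bonds or arenes; ending it by halide transfer from the Lewis acid to give a 2-bromo-1-acylcycloalkene is the untested extension. No ring is closed: the existing ring grows by one carbon through a 1,2-alkyl shift across the exocyclic C=C bond, and no stereocentre is formed (the new alkene is endocyclic and tetrasubstituted, C4 is untouched). The step needs migration of the CH2 carbon C6 and not of the quaternary C3: in the alkenyldiazonium ion the acetyl group should sit syn to the small CH2 and the slim N2+ syn to CMe2, which places C6 anti to the leaving group, and C3 is a poorer migrating group because of the inductive pull of the C4–Br bond. It also needs bromide capture at C2 to outrun a 1,2-methyl shift from C3, which the contact ion pair and the poor overlap of the C3–CH3 bonds with the in-plane empty orbital of the bent ring cation should secure.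

Step 6
Reactants: 8 1-[(4R)-2,4-dibromo-3,3-dimethylcyclohex-1-en-1-yl]ethan-1-one
Product: 10 2-bromo-1-[(4R)-2,4-dibromo-3,3-dimethylcyclohex-1-en-1-yl]ethan-1-one, via silyl enol ether 9 (not isolated)
Conditions: TMSOTf, Et3N, CH2Cl2, 0 °C; then NBS, NaHCO3, THF, −78 to 0 °C
Reagents that add atoms: trimethylsilyl triflate, C[Si](C)(C)OS(=O)(=O)C(F)(F)F (atoms kept only in 9); N-bromosuccinimide, O=C1CCC(=O)N1Br
Why: Soft enolisation followed by electrophilic bromination of the silyl enol ether should be regiospecific, because the methyl group is the only enolisable position (the ring CH2 at C6 is cross-conjugated and C3 is quaternary).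

Step 7
Reactants: 10 2-bromo-1-[(4R)-2,4-dibromo-3,3-dimethylcyclohex-1-en-1-yl]ethan-1-one
Product: 11 (1R)-2-bromo-1-[(4R)-2,4-dibromo-3,3-dimethylcyclohex-1-en-1-yl]ethan-1-ol
Conditions: (R)-Me-CBS (20 mol %), BH3·SMe2 (0.7 equiv), THF, −20 °C; MeOH quench
Reagents that add atoms: none
Why: Corey–Bakshi–Shibata reduction of an α-bromo ketone, where the bulky tetrasubstituted cycloalkenyl group should act as the large substituent as aryl does in aryl bromomethyl ketones, so the (R)-catalyst should give the (R)-bromohydrin under reagent control.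

Step 8
Reactants: 11 (1R)-2-bromo-1-[(4R)-2,4-dibromo-3,3-dimethylcyclohex-1-en-1-yl]ethan-1-ol
Product: 12 (4R)-2,4-dibromo-1-[(1S)-2-bromo-1-chloroethyl]-3,3-dimethylcyclohex-1-ene
Conditions: PPh3, NCS, CH2Cl2, −20 °C to rt
Reagents that add atoms: N-chlorosuccinimide, O=C1CCC(=O)N1Cl
Why: Appel-type chlorination through the alkoxyphosphonium chloride ion pair should proceed by SN2 with inversion to the (S)-chloride; SN2′ attack is blocked because the far alkene carbon C2 is fully substituted and flanked by the quaternary C3.

**Compound list**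
1 | 2,2-dimethylcyclopentane-1,3-dione | CC1(C)C(=O)CCC1=O | starting material
2 | (3S)-3-hydroxy-2,2-dimethylcyclopentan-1-one | CC1(C)C(=O)CC[C@@H]1O | intermediate
3 | (1S)-2,2-dimethyl-3-oxocyclopentyl trifluoromethanesulfonate | CC1(C)C(=O)CC[C@@H]1OS(=O)(=O)C(F)(F)F | intermediate
4 | (3R)-3-bromo-2,2-dimethylcyclopentan-1-one | CC1(C)C(=O)CC[C@H]1Br | intermediate
5 | 1,1,1-trifluoropentane-2,4-dione | CC(=O)CC(=O)C(F)(F)F | starting material
6 | 1-diazopropan-2-one | CC(=O)C=[N+]=[N-] | intermediate
7 | 1-[(3R)-3-bromo-1-hydroxy-2,2-dimethylcyclopentyl]-1-diazopropan-2-one (both C1 epimers) | CC(=O)C(=[N+]=[N-])C1(O)CC[C@@H](Br)C1(C)C | intermediate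
8 | 1-[(4R)-2,4-dibromo-3,3-dimethylcyclohex-1-en-1-yl]ethan-1-one | CC1(C)C(Br)=C(C(C)=O)CC[C@H]1Br | intermediate
9 | {1-[(4R)-2,4-dibromo-3,3-dimethylcyclohex-1-en-1-yl]ethenyl}oxy(trimethyl)silane | CC1(C)C(Br)=C(C(=C)O[Si](C)(C)C)CC[C@H]1Br | intermediate
10 | 2-bromo-1-[(4R)-2,4-dibromo-3,3-dimethylcyclohex-1-en-1-yl]ethan-1-one | CC1(C)C(Br)=C(C(=O)CBr)CC[C@H]1Br | intermediate
11 | (1R)-2-bromo-1-[(4R)-2,4-dibromo-3,3-dimethylcyclohex-1-en-1-yl]ethan-1-ol | CC1(C)C(Br)=C([C@@H](O)CBr)CC[C@H]1Br | intermediate
12 | (4R)-2,4-dibromo-1-[(1S)-2-bromo-1-chloroethyl]-3,3-dimethylcyclohex-1-ene | CC1(C)C(Br)=C([C@H](Cl)CBr)CC[C@H]1Br | target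

**Step count and risks**
Total steps: 8. Longest linear sequence: 7 steps (steps 1, 2, 4, 5, 6, 7, 8); step 3 is a one-step branch.

Steps most likely to fail:

1. Step 5 (proposed new method). The quaternary carbon may migrate in place of the methylene carbon, or the ring vinyl cation may undergo methyl shift or proton loss before bromide capture. The fallback uses known chemistry, sets out from compound 4 and comes back at compound 8. Compound 4 is homologated with TMSCHN2 and BF3·OEt2 (CH2Cl2, −78 °C), where the less substituted α-carbon migrates, to (3R)-3-bromo-2,2-dimethyl-6-(trimethylsilyl)cyclohexan-1-one F1. Acidic work-up desilylates this to (3R)-3-bromo-2,2-dimethylcyclohexan-1-one F2. Arnold–Vilsmeier bromoformylation (PBr3, DMF, CHCl3, 0 to 60 °C), possible only toward the CH2 side, should give (4R)-2,4-dibromo-3,3-dimethylcyclohex-1-ene-1-carbaldehyde F3. MeMgBr (THF, −78 °C) should give 1-[(4R)-2,4-dibromo-3,3-dimethylcyclohex-1-en-1-yl]ethan-1-ol F4 as a mixture of carbinol epimers, and Dess–Martin oxidation returns 8. The ring is still made by expansion of the five-membered ring.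

2. Step 2. Backside attack at the neopentylic carbon may be outrun by elimination or skeletal rearrangement of the triflate. The fallback forms the C–Br bond on an sp2 carbon and creates the quaternary centre in the same event. It does not use compounds 1–3: it sets out from commercial 2-methylcyclopent-2-en-1-one F5 and comes back at compound 4. Catalytic asymmetric methyl addition (Me2Zn, Ti(OiPr)4, chiral bis(sulfonamide) diol ligand) should give (1S)-1,2-dimethylcyclopent-2-en-1-ol F6. NBS (CH2Cl2, −20 °C) should then trigger a bromonium semipinacol rearrangement: the bromonium ion forms syn to the hydroxyl and the methyl group migrates anti to it, which transfers the carbinol configuration to the (R)-C–Br centre of 4.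

3. Step 8. The neighbouring bromine may participate, or the allylic centre may ionise, so that inversion is incomplete or the halogens exchange positions. The fallback installs chlorine first and bromine last. It sets out from compound 8 and comes back at compound 12.
   - TBSOTf/Et3N should give the silyl enol ether tert-butyl({1-[(4R)-2,4-dibromo-3,3-dimethylcyclohex-1-en-1-yl]ethenyl}oxy)dimethylsilane F7.
   - Rubottom oxidation (mCPBA, NaHCO3, CH2Cl2) with silyl migration should give 2-{[tert-butyl(dimethyl)silyl]oxy}-1-[(4R)-2,4-dibromo-3,3-dimethylcyclohex-1-en-1-yl]ethan-1-one F8.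
   - (R)-Me-CBS/BH3·SMe2 should give (1R)-2-{[tert-butyl(dimethyl)silyl]oxy}-1-[(4R)-2,4-dibromo-3,3-dimethylcyclohex-1-en-1-yl]ethan-1-ol F9.
   - PPh3/NCS, now without a participating halogen, should give tert-butyl{(2S)-2-chloro-2-[(4R)-2,4-dibromo-3,3-dimethylcyclohex-1-en-1-yl]ethoxy}dimethylsilane F10.
   - HF·pyridine should give (2S)-2-chloro-2-[(4R)-2,4-dibromo-3,3-dimethylcyclohex-1-en-1-yl]ethan-1-ol F11.
   - CBr4/PPh3 at the primary alcohol gives 12.

Further compounds
F1 | step 5 | (3R)-3-bromo-2,2-dimethyl-6-(trimethylsilyl)cyclohexan-1-one (C6 epimers) | CC1(C)C(=O)C([Si](C)(C)C)CC[C@H]1Br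
F2 | step 5 | (3R)-3-bromo-2,2-dimethylcyclohexan-1-one | CC1(C)C(=O)CCC[C@H]1Br
F3 | step 5 | (4R)-2,4-dibromo-3,3-dimethylcyclohex-1-ene-1-carbaldehyde | CC1(C)C(Br)=C(C=O)CC[C@H]1Br
F4 | step 5 | 1-[(4R)-2,4-dibromo-3,3-dimethylcyclohex-1-en-1-yl]ethan-1-ol (carbinol epimers) | CC1(C)C(Br)=C(C(C)O)CC[C@H]1Br
F5 | step 2 | 2-methylcyclopent-2-en-1-one | CC1=CCCC1=O
F6 | step 2 | (1S)-1,2-dimethylcyclopent-2-en-1-ol | C[C@]1(O)CCC=C1C
F7 | step 8 | tert-butyl({1-[(4R)-2,4-dibromo-3,3-dimethylcyclohex-1-en-1-yl]ethenyl}oxy)dimethylsilane | CC1(C)C(Br)=C(C(=C)O[Si](C)(C)C(C)(C)C)CC[C@H]1Br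
F8 | step 8 | 2-{[tert-butyl(dimethyl)silyl]oxy}-1-[(4R)-2,4-dibromo-3,3-dimethylcyclohex-1-en-1-yl]ethan-1-one | CC1(C)C(Br)=C(C(=O)CO[Si](C)(C)C(C)(C)C)CC[C@H]1Br
F9 | step 8 | (1R)-2-{[tert-butyl(dimethyl)silyl]oxy}-1-[(4R)-2,4-dibromo-3,3-dimethylcyclohex-1-en-1-yl]ethan-1-ol | CC1(C)C(Br)=C([C@@H](O)CO[Si](C)(C)C(C)(C)C)CC[C@H]1Br
F10 | step 8 | tert-butyl{(2S)-2-chloro-2-[(4R)-2,4-dibromo-3,3-dimethylcyclohex-1-en-1-yl]ethoxy}dimethylsilane | CC1(C)C(Br)=C([C@H](Cl)CO[Si](C)(C)C(C)(C)C)CC[C@H]1Br
F11 | step 8 | (2S)-2-chloro-2-[(4R)-2,4-dibromo-3,3-dimethylcyclohex-1-en-1-yl]ethan-1-ol | CC1(C)C(Br)=C([C@H](Cl)CO)CC[C@H]1Br
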